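**Strategy.** Everything rests on cutting C8–C9, the bond between the two cis carbinol carbons of the cyclohexane (C5–C10): C8–O is the ring oxygen of the trans-fused γ-lactone (C7–C11–C12), C9–O carries the isobutyrate. One operation with SmI2 joins the C8 and C9 aldehyde carbons of an acyclic hexanedial to the cis-diol, which closes the carbocycle, and lets the C8 alkoxide attack the C12 methyl ester, which closes the lactone and leaves only C9–OH free. The precursor is dialdehyde 29, in which C1, C5, C6, C7 and C10 are already set by malate double alkylation, an oxazolidinone hydroxymethylation and a syn-aldol.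

Key step: step 19

Remark: atoms are numbered as in the target (ring C5–C10; oxirane C1/C2; lactone carbons C11–C13 on C7/C8; acrolein C4, C3, C15 on C5), and every intermediate is labelled with these numbers.

Step 1
Reactants: 1 dimethyl (R)-malate
Product: 3 dimethyl (2R,3S)-3-allyl-2-hydroxysuccinate, via dilithium alkoxide enolate 2 (not isolated)
Conditions: LiN(iPr)2 (2.2 equiv), THF, −78 → −20 °C; allyl bromide, −78 → −10 °C; AcOH
Reagents that add atoms: allyl bromide, C=CCBr
Why: Fráter–Seebach alkylation: the lithium-chelated dianion of the β-hydroxy ester should be allylated on the face opposite to the ester group on the carbinol carbon, which places the allyl chain (later C5–C4) anti to the hydroxyl and leaves C1 untouched.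

Step 2
Reactants: 3 dimethyl (2R,3S)-3-allyl-2-hydroxysuccinate
Product: 5 dimethyl (2R,3R)-3-allyl-2-hydroxy-3-methylsuccinate, via dilithium alkoxide enolate 4 (not isolated)
Conditions: LiN(iPr)2 (2.5 equiv), THF, DMPU, −78 → −10 °C; MeI, −78 → 0 °C; AcOH
Reagents that add atoms: iodomethane, CI
Why: A second Fráter–Seebach alkylation on the same chelate face: methyl should enter anti to the alkoxide and push the allyl group syn, which sets quaternary C10 relative to C1 whichever C3 epimer of 3 is used, since both give the same enolate.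

Step 3
Reactants: 5 dimethyl (2R,3R)-3-allyl-2-hydroxy-3-methylsuccinate
Product: 6 (2R,3S)-3-allyl-3-methylbutane-1,2,4-triol
Conditions: LiAlH4, THF, 0 °C → reflux; H2O, aq. NaOH
Reagents that add atoms: none
Why: LiAlH4 reduction of both esters to primary alcohols; no stereocentre is involved.

Step 4
Reactants: 6 (2R,3S)-3-allyl-3-methylbutane-1,2,4-triol
Product: 7 dioxolane alcohol (C9–OH free)
Conditions: 2,2-dimethoxypropane, acetone, TsOH (cat.), rt
Reagents that add atoms: 2,2-dimethoxypropane, COC(C)(C)OC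
Why: Acid-catalysed acetonide formation under thermodynamic control, in which the terminal 1,2-diol should close the five-membered dioxolane in preference to a 1,3-dioxane that would carry an axial acetal methyl group, so that only the neopentyl C9 hydroxyl stays free.

Step 5
Reactants: 7 dioxolane alcohol
Product: 8 dioxolane benzoate
Conditions: BzCl, pyridine, DMAP (cat.), CH2Cl2, 0 °C → rt
Reagents that add atoms: benzoyl chloride, O=C(Cl)c1ccccc1
Why: DMAP-catalysed O-acylation of the remaining primary alcohol; the benzoate is inert to the oxidant of step 6 and to the chemistry of steps 12 to 16 and is removed in step 17 together with the lactone.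

Step 6
Reactants: 8 dioxolane benzoate
Product: 9 benzoyloxy dioxolanyl butanoic acid
Conditions: RuCl3·xH2O (cat.), NaIO4, CCl4/MeCN/H2O, rt
Reagents that add atoms: sodium periodate, [Na+].[O-]I(=O)(=O)=O
Why: Sharpless RuO4 cleavage of the terminal alkene (catalytic ruthenium reoxidised by NaIO4) should give the acid one carbon shorter, whose carboxyl carbon is C4; acetonide and benzoate do not react.

Step 7
Reactants: 9 benzoyloxy dioxolanyl butanoic acid; 10 (S)-4-benzyloxazolidin-2-one
Product: 12 acyl oxazolidinone of acid 9, via mixed pivalic anhydride 11 (not isolated)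
Conditions: PivCl, Et3N, THF, −20 °C; then 10, LiCl, −20 °C → rt
Reagents that add atoms: none
Why: N-acylation of the oxazolidinone through the mixed pivalic anhydride, the nucleophile attacking the unhindered CH2C=O carbonyl and not the tert-butyl carbonyl.

Step 8
Reactants: 13 monomethyl succinate; 10 (S)-4-benzyloxazolidin-2-one
Product: 15 succinate imide, via mixed pivalic anhydride 14 (not isolated)
Conditions: PivCl, Et3N, THF, −20 °C; then 10, LiCl, −20 °C → rt
Reagents that add atoms: none
Why: The same mixed-anhydride N-acylation as in step 7.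

Step 9
Reactants: 15 succinate imide
Product: 18 lactone imide, via titanium enolate 16 (not isolated), via hydroxymethyl ester 17 (not isolated)
Conditions: TiCl4, iPr2NEt, CH2Cl2, 0 °C; 1,3,5-trioxane, TiCl4, 0 °C; aq. NH4Cl; then TsOH (cat.), CH2Cl2, rt
Reagents that add atoms: 1,3,5-trioxane, C1OCOCO1
Why: Evans titanium-enolate hydroxymethylation: the chelated (Z)-enolate should be attacked by TiCl4-activated trioxane on the face opposite to the benzyl group, which sets C7, and the γ-hydroxy ester then lactonises under acid (5-exo-trig), masking C8–O and C12 together.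

Step 10
Reactants: 18 lactone imide
Product: 19 lactone thioester
Conditions: EtSH, n-BuLi, THF, 0 °C; AcOH
Reagents that add atoms: ethanethiol, CCS
Why: Thiolysis of the exocyclic imide carbonyl by lithium ethanethiolate (acyl substitution) gives the thioester and frees the auxiliary, and it avoids a free hydroxymethyl lactone, which could racemise by translactonisation.

Step 11
Reactants: 19 lactone thioester
Product: 20 (3R)-5-oxooxolane-3-carbaldehyde
Conditions: Et3SiH, Pd/C (10%), acetone, rt
Reagents that add atoms: none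
Why: Fukuyama reduction (palladium-catalysed hydrosilane reduction of a thioester) stops at the aldehyde under neutral conditions that leave the lactone and the α-stereocentre C7 alone; the aldehyde is used crude.

Step 12
Reactants: 12 acyl oxazolidinone of acid 9; 20 (3R)-5-oxooxolane-3-carbaldehyde
Product: 22 syn-aldol imide, via dibutylboron enolate 21 (not isolated)
Conditions: Bu2BOTf, iPr2NEt, CH2Cl2, −78 → 0 °C; 20, −78 → 0 °C; pH 7 buffer, MeOH, H2O2, 0 °C
Reagents that add atoms: none
Why: Evans syn-aldol reaction: the (Z)-boron enolate should react through a Zimmerman–Traxler chair on the enolate face left open by the benzyl group of the dipole-opposed (S)-auxiliary, so that C5 and C6 are set together as the syn pair (C6–OH syn to the C10 branch) under reagent control.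

Step 13
Reactants: 22 syn-aldol imide
Product: 23 hydroxy thioester
Conditions: EtSH, n-BuLi, THF, 0 °C → rt; AcOH
Reagents that add atoms: ethanethiol, CCS
Why: Thiolysis of the imide as in step 10; the small thiolate should reach the hindered exocyclic carbonyl, and the thioester is the handle for the ketone synthesis of step 15.

Step 14
Reactants: 23 hydroxy thioester
Product: 24 silyloxy thioester
Conditions: TBSOTf, 2,6-lutidine, CH2Cl2, −78 → 0 °C
Reagents that add atoms: tert-butyldimethylsilyl triflate, CC(C)(C)[Si](C)(C)OS(=O)(=O)C(F)(F)F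
Why: Silylation of the secondary C6 alcohol; the silyl ether later blocks lactonisation at C6–O and shields the upper ring face in step 19.

Step 15
Reactants: 24 silyloxy thioester
Product: 25 methyl ketone
Conditions: Me2CuLi, Et2O, −78 → −40 °C; aq. NH4Cl
Reagents that add atoms: lithium dimethylcuprate, [Li+].C[Cu-]C
Why: Acylation of the Gilman cuprate by the thioester (ketone synthesis) should give the methyl ketone at C4 at low temperature without attack on lactone, benzoate or product ketone and without epimerising C5.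

Step 16
Reactants: 25 methyl ketone
Product: 26 isopropenyl lactone benzoate
Conditions: Zn, CH2Br2, TiCl4 (preformed Lombardo reagent), THF/CH2Cl2, 0 °C → rt
Reagents that add atoms: dibromomethane, BrCBr
Why: Lombardo methylenation: the non-basic titanium–zinc methylene reagent should convert the hindered, enolisable methyl ketone into the isopropenyl group without epimerisation at C5 or β-elimination of the C6 silyloxy group, and it does not touch the esters.

Step 17
Reactants: 26 isopropenyl lactone benzoate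
Product: 28 diol methyl ester, via potassium carboxylate 27 (not isolated)
Conditions: KOH, MeOH/H2O, 40 °C; solid CO2; concentrate; then MeI, DMF, 0 °C
Reagents that add atoms: potassium hydroxide, [K+].[OH-]; iodomethane, CI
Why: Saponification opens the lactone and removes the benzoate, and SN2 methylation of the potassium carboxylate in the presence of hydrogencarbonate only gives the methyl ester without acid, so that the γ-hydroxy ester should not relactonise before step 18.

Step 18
Reactants: 28 diol methyl ester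
Product: 29 dialdehyde
Conditions: Dess–Martin periodinane, NaHCO3, CH2Cl2, 0 °C → rt
Reagents that add atoms: none
Why: Dess–Martin oxidation of both primary alcohols under buffered conditions should give the dialdehyde without epimerisation at C7 or β-elimination of the C6 silyloxy group; it is used at once.

Step 19
Reactants: 29 dialdehyde
Product: 31 hydroxy lactone, via cis-diol methyl ester 30 (not isolated)
Conditions: SmI2 (2.5 equiv), THF, −78 °C → rt; aq. NaHCO3
Reagents that add atoms: none
Why: Two single-electron transfers from divalent samarium turn the C8 and C9 aldehydes into ketyls that are held on trivalent samarium in one chelate and couple, forming C8–C9; this is the known SmI2 pinacol coupling of 1,6-dialdehydes, which gives cis-cyclohexane-1,2-diols. The carbocycle closes by attack of the C8 ketyl on the samarium-bound C9 carbonyl carbon in a 6-exo-trig sense through a chair, and the lactone closes by 5-exo-trig acyl substitution of the C8 samarium alkoxide on the C12 methyl ester with loss of methoxide. The cis relationship of the new centres C8 and C9 comes from the samarium bridge; their face comes from the chair that keeps the C5 isopropenyl group, the C7 acetate arm and the C10 dioxolanyl group equatorial, in which the C6 silyloxy group and the C10 methyl group are both axial on the upper face, so that the C8 oxygen can only be equatorial on the lower face (an axial C8–O would be syn-axial to both) and the bridged C9 oxygen becomes axial, trans to the C10 methyl. The lactone needs a choice between the two new alkoxides, and geometry secures it: the equatorial C8 oxygen is gauche to the equatorial C7 arm, whereas the axial C9 oxygen lies on the face opposite to that arm and cannot reach C12, and the C6 oxygen is silylated. HMPA is left out so that ketyl addition to the unactivated isopropenyl group and over-reduction stay slower than the coupling of the two aldehydes.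

Step 20
Reactants: 31 hydroxy lactone
Product: 32 C9 isobutyrate
Conditions: (iPrCO)2O, Et3N, DMAP, CH2Cl2, rt → 40 °C
Reagents that add atoms: isobutyric anhydride, CC(C)C(=O)OC(=O)C(C)C
Why: DMAP-catalysed acylation of the only free hydroxyl (C9–OH, axial and neopentyl, hence anhydride and DMAP).

Step 21
Reactants: 32 C9 isobutyrate
Product: 33 C1/C2 diol
Conditions: AcOH/H2O (4:1), 40 °C
Reagents that add atoms: none
Why: Acid-catalysed hydrolysis of the terminal acetonide; the hindered secondary silyl ether, the lactone and the isobutyrate should survive aqueous acetic acid.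

Step 22
Reactants: 33 C1/C2 diol
Product: 35 oxirane, via primary tosylate 34 (not isolated)
Conditions: TsCl, Et3N, Bu2SnO (cat.), CH2Cl2, 0 °C; then DBU, rt
Reagents that add atoms: none
Why: Tin-catalysed selective sulfonylation of the primary hydroxyl followed by intramolecular Williamson closure (3-exo-tet) by the C1 hydroxyl; the C1–O bond is never broken, so C1 keeps its configuration.

Step 23
Reactants: 35 oxirane
Product: 39 α-methylene lactone, via lithium enolate 36 (not isolated), via Mannich base 37 (not isolated), via trimethylammonium iodide 38 (not isolated)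
Conditions: LiN(iPr)2 (1.1 equiv), THF, −78 °C; CH2=NMe2+ I−, −78 → 0 °C; then MeI, MeOH, rt; then aq. NaHCO3, CH2Cl2
Reagents that add atoms: N,N-dimethylmethyleneiminium iodide (Eschenmoser's salt), C=[N+](C)C.[I-]
Why: α-Methylenation by Mannich reaction of the lactone enolate, N-methylation and Hofmann-type elimination; at −78 °C the base should remove the lactone α-proton (more acidic and more accessible than the isobutyrate α-proton), and the oxirane offers no β-hydrogen on C10 for a lithium amide.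

Step 24
Reactants: 39 α-methylene lactone
Product: 40 C6 alcohol
Conditions: HF·pyridine, pyridine, THF, 0 °C → rt
Reagents that add atoms: none
Why: Fluoride-mediated desilylation with pyridine-buffered HF·pyridine, conditions under which oxiranes, esters and α-methylene lactones are known to survive.

Step 25
Reactants: 40 C6 alcohol
Product: 41 C15 allylic alcohol
Conditions: SeO2 (cat.), tBuOOH, CH2Cl2, rt
Reagents that add atoms: tert-butyl hydroperoxide, CC(C)(C)OO
Why: SeO2 allylic oxidation (ene reaction then [2,3]-sigmatropic shift) of the electron-rich isopropenyl group at its methyl carbon C15, the electron-poor methylene lactone being inert and the C5 methine being shielded by C10 and C6.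

Step 26
Reactants: 41 C15 allylic alcohol
Product: 42 target CNP0519565.1
Conditions: MnO2, CH2Cl2, rt
Reagents that add atoms: none
Why: MnO2 oxidises the allylic primary alcohol to the enal and leaves the non-allylic secondary C6 hydroxyl untouched.

**Compound list**

1 | dimethyl (2R)-2-hydroxybutanedioate (dimethyl (R)-malate) | COC(=O)C[C@@H](O)C(=O)OC | starting material
2 | dilithium alkoxide enolate of 1 | [Li+].[Li+].COC([O-])=C[C@@H]([O-])C(=O)OC | intermediate (not isolated)
3 | dimethyl (2R,3S)-2-hydroxy-3-(prop-2-en-1-yl)butanedioate | COC(=O)[C@@H](CC=C)[C@@H](O)C(=O)OC | intermediate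
4 | dilithium alkoxide enolate of 3 | [Li+].[Li+].COC([O-])=C(CC=C)[C@@H]([O-])C(=O)OC | intermediate (not isolated)
5 | dimethyl (2R,3R)-2-hydroxy-3-methyl-3-(prop-2-en-1-yl)butanedioate | COC(=O)[C@@](CC=C)(C)[C@@H](O)C(=O)OC | intermediate
6 | (2R,3S)-3-methyl-3-(prop-2-en-1-yl)butane-1,2,4-triol | OC[C@@](CC=C)(C)[C@@H](O)CO | intermediate
7 | (2S)-2-[(4R)-2,2-dimethyl-1,3-dioxolan-4-yl]-2-methylpent-4-en-1-ol | OC[C@@](CC=C)(C)[C@@H]1COC(C)(C)O1 | intermediate
8 | (2S)-2-[(4R)-2,2-dimethyl-1,3-dioxolan-4-yl]-2-methylpent-4-en-1-yl benzoate | O=C(OC[C@@](CC=C)(C)[C@@H]1COC(C)(C)O1)c1ccccc1 | intermediate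
9 | (3S)-4-(benzoyloxy)-3-[(4R)-2,2-dimethyl-1,3-dioxolan-4-yl]-3-methylbutanoic acid | O=C(OC[C@@](CC(=O)O)(C)[C@@H]1COC(C)(C)O1)c1ccccc1 | intermediate
10 | (4S)-4-benzyl-1,3-oxazolidin-2-one | O=C1N[C@@H](Cc2ccccc2)CO1 | starting material
11 | mixed anhydride of acid 9 and 2,2-dimethylpropanoic acid | O=C(OC[C@@](CC(=O)OC(=O)C(C)(C)C)(C)[C@@H]1COC(C)(C)O1)c1ccccc1 | intermediate (not isolated)
12 | (2S)-4-[(4S)-4-benzyl-2-oxo-1,3-oxazolidin-3-yl]-2-[(4R)-2,2-dimethyl-1,3-dioxolan-4-yl]-2-methyl-4-oxobutyl benzoate | O=C(OC[C@@](CC(=O)N1[C@@H](Cc2ccccc2)COC1=O)(C)[C@@H]1COC(C)(C)O1)c1ccccc1 | intermediate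
13 | 4-methoxy-4-oxobutanoic acid (monomethyl succinate) | COC(=O)CCC(=O)O | starting material
14 | mixed anhydride of acid 13 and 2,2-dimethylpropanoic acid | COC(=O)CCC(=O)OC(=O)C(C)(C)C | intermediate (not isolated)
15 | methyl 4-[(4S)-4-benzyl-2-oxo-1,3-oxazolidin-3-yl]-4-oxobutanoate | COC(=O)CCC(=O)N1[C@@H](Cc2ccccc2)COC1=O | intermediate
16 | (Z)-trichlorotitanium enolate of 15 | COC(=O)C/C=C(\O[Ti](Cl)(Cl)Cl)N1[C@@H](Cc2ccccc2)COC1=O | intermediate (not isolated)
17 | methyl (3R)-4-[(4S)-4-benzyl-2-oxo-1,3-oxazolidin-3-yl]-3-(hydroxymethyl)-4-oxobutanoate | OC[C@@H](CC(=O)OC)C(=O)N1[C@@H](Cc2ccccc2)COC1=O | intermediate (not isolated)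
18 | (4S)-4-benzyl-3-[(3R)-5-oxooxolane-3-carbonyl]-1,3-oxazolidin-2-one | O=C1OC[C@@H](C1)C(=O)N1[C@@H](Cc2ccccc2)COC1=O | intermediate
19 | S-ethyl (3R)-5-oxooxolane-3-carbothioate | O=C1OC[C@@H](C1)C(=O)SCC | intermediate
20 | (3R)-5-oxooxolane-3-carbaldehyde | O=C1OC[C@@H](C1)C=O | intermediate
21 | (Z)-dibutylboron enolate of 12 | O=C(OC[C@@](/C=C(\OB(CCCC)CCCC)N1[C@@H](Cc2ccccc2)COC1=O)(C)[C@@H]1COC(C)(C)O1)c1ccccc1 | intermediate (not isolated)
22 | (2S,3S,4R)-3-[(4S)-4-benzyl-2-oxo-1,3-oxazolidine-3-carbonyl]-2-[(4R)-2,2-dimethyl-1,3-dioxolan-4-yl]-4-hydroxy-2-methyl-4-[(3R)-5-oxooxolan-3-yl]butyl benzoate | O=C1OC[C@@H](C1)[C@@H](O)[C@@H](C(=O)N1[C@@H](Cc2ccccc2)COC1=O)[C@@](C)(COC(=O)c1ccccc1)[C@@H]1COC(C)(C)O1 | intermediate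
23 | (2S,3S,4R)-2-[(4R)-2,2-dimethyl-1,3-dioxolan-4-yl]-3-[(ethylsulfanyl)carbonyl]-4-hydroxy-2-methyl-4-[(3R)-5-oxooxolan-3-yl]butyl benzoate | O=C1OC[C@@H](C1)[C@@H](O)[C@@H](C(=O)SCC)[C@@](C)(COC(=O)c1ccccc1)[C@@H]1COC(C)(C)O1 | intermediate
24 | (2S,3S,4R)-4-[(tert-butyldimethylsilyl)oxy]-2-[(4R)-2,2-dimethyl-1,3-dioxolan-4-yl]-3-[(ethylsulfanyl)carbonyl]-2-methyl-4-[(3R)-5-oxooxolan-3-yl]butyl benzoate | O=C1OC[C@@H](C1)[C@@H](O[Si](C)(C)C(C)(C)C)[C@@H](C(=O)SCC)[C@@](C)(COC(=O)c1ccccc1)[C@@H]1COC(C)(C)O1 | intermediate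
25 | (2S,3S,4R)-3-acetyl-4-[(tert-butyldimethylsilyl)oxy]-2-[(4R)-2,2-dimethyl-1,3-dioxolan-4-yl]-2-methyl-4-[(3R)-5-oxooxolan-3-yl]butyl benzoate | O=C1OC[C@@H](C1)[C@@H](O[Si](C)(C)C(C)(C)C)[C@@H](C(C)=O)[C@@](C)(COC(=O)c1ccccc1)[C@@H]1COC(C)(C)O1 | intermediate
26 | (2S,3S,4S)-4-[(tert-butyldimethylsilyl)oxy]-2-[(4R)-2,2-dimethyl-1,3-dioxolan-4-yl]-2-methyl-4-[(3R)-5-oxooxolan-3-yl]-3-(prop-1-en-2-yl)butyl benzoate | O=C1OC[C@@H](C1)[C@@H](O[Si](C)(C)C(C)(C)C)[C@@H](C(C)=C)[C@@](C)(COC(=O)c1ccccc1)[C@@H]1COC(C)(C)O1 | intermediate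
27 | potassium (3R,4S,5S,6S)-4-[(tert-butyldimethylsilyl)oxy]-6-[(4R)-2,2-dimethyl-1,3-dioxolan-4-yl]-7-hydroxy-3-(hydroxymethyl)-6-methyl-5-(prop-1-en-2-yl)heptanoate | OC[C@@H](CC(=O)[O-])[C@@H](O[Si](C)(C)C(C)(C)C)[C@@H](C(C)=C)[C@@](C)(CO)[C@@H]1COC(C)(C)O1.[K+] | intermediate (not isolated)
28 | methyl (3R,4S,5S,6S)-4-[(tert-butyldimethylsilyl)oxy]-6-[(4R)-2,2-dimethyl-1,3-dioxolan-4-yl]-7-hydroxy-3-(hydroxymethyl)-6-methyl-5-(prop-1-en-2-yl)heptanoate | OC[C@@H](CC(=O)OC)[C@@H](O[Si](C)(C)C(C)(C)C)[C@@H](C(C)=C)[C@@](C)(CO)[C@@H]1COC(C)(C)O1 | intermediate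
29 | methyl (3S,4S,5S,6R)-4-[(tert-butyldimethylsilyl)oxy]-6-[(4R)-2,2-dimethyl-1,3-dioxolan-4-yl]-3-formyl-6-methyl-7-oxo-5-(prop-1-en-2-yl)heptanoate | O=C[C@@H](CC(=O)OC)[C@@H](O[Si](C)(C)C(C)(C)C)[C@@H](C(C)=C)[C@](C)([C@@H]1COC(C)(C)O1)C=O | intermediate (precursor of the key step)
30 | methyl [(1R,2S,3S,4S,5S,6R)-2-[(tert-butyldimethylsilyl)oxy]-4-[(4R)-2,2-dimethyl-1,3-dioxolan-4-yl]-5,6-dihydroxy-4-methyl-3-(prop-1-en-2-yl)cyclohexyl]acetate | COC(=O)C[C@H]1[C@@H](O[Si](C)(C)C(C)(C)C)[C@@H](C(C)=C)[C@](C)([C@@H]2COC(C)(C)O2)[C@H](O)[C@@H]1O | intermediate (not isolated)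
31 | (3aR,4S,5S,6S,7S,7aR)-4-[(tert-butyldimethylsilyl)oxy]-6-[(4R)-2,2-dimethyl-1,3-dioxolan-4-yl]-7-hydroxy-6-methyl-5-(prop-1-en-2-yl)hexahydro-1-benzofuran-2(3H)-one | O=C1C[C@H]2[C@@H](O[Si](C)(C)C(C)(C)C)[C@@H](C(C)=C)[C@](C)([C@@H]3COC(C)(C)O3)[C@H](O)[C@@H]2O1 | intermediate (product of the key step)
32 | (3aR,4S,5S,6R,7S,7aR)-4-[(tert-butyldimethylsilyl)oxy]-6-[(4R)-2,2-dimethyl-1,3-dioxolan-4-yl]-6-methyl-2-oxo-5-(prop-1-en-2-yl)octahydro-1-benzofuran-7-yl 2-methylpropanoate | O=C1C[C@H]2[C@@H](O[Si](C)(C)C(C)(C)C)[C@@H](C(C)=C)[C@](C)([C@@H]3COC(C)(C)O3)[C@H](OC(=O)C(C)C)[C@@H]2O1 | intermediate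
33 | (3aR,4S,5S,6R,7S,7aR)-4-[(tert-butyldimethylsilyl)oxy]-6-[(1R)-1,2-dihydroxyethyl]-6-methyl-2-oxo-5-(prop-1-en-2-yl)octahydro-1-benzofuran-7-yl 2-methylpropanoate | O=C1C[C@H]2[C@@H](O[Si](C)(C)C(C)(C)C)[C@@H](C(C)=C)[C@](C)([C@@H](O)CO)[C@H](OC(=O)C(C)C)[C@@H]2O1 | intermediate
34 | (3aR,4S,5S,6R,7S,7aR)-4-[(tert-butyldimethylsilyl)oxy]-6-[(1R)-1-hydroxy-2-{[(4-methylphenyl)sulfonyl]oxy}ethyl]-6-methyl-2-oxo-5-(prop-1-en-2-yl)octahydro-1-benzofuran-7-yl 2-methylpropanoate | O=C1C[C@H]2[C@@H](O[Si](C)(C)C(C)(C)C)[C@@H](C(C)=C)[C@](C)([C@@H](O)COS(=O)(=O)c3ccc(C)cc3)[C@H](OC(=O)C(C)C)[C@@H]2O1 | intermediate (not isolated)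
35 | (3aR,4S,5S,6R,7S,7aR)-4-[(tert-butyldimethylsilyl)oxy]-6-methyl-6-[(2R)-oxiran-2-yl]-2-oxo-5-(prop-1-en-2-yl)octahydro-1-benzofuran-7-yl 2-methylpropanoate | O=C1C[C@H]2[C@@H](O[Si](C)(C)C(C)(C)C)[C@@H](C(C)=C)[C@](C)([C@@H]3CO3)[C@H](OC(=O)C(C)C)[C@@H]2O1 | intermediate
36 | lithium enolate of lactone 35 | [Li+].[O-]C1=C[C@H]2[C@@H](O[Si](C)(C)C(C)(C)C)[C@@H](C(C)=C)[C@](C)([C@@H]3CO3)[C@H](OC(=O)C(C)C)[C@@H]2O1 | intermediate (not isolated)
37 | 3-[(dimethylamino)methyl] derivative of 35 (C11 epimers) | CN(C)CC1C(=O)O[C@@H]2[C@@H]1[C@@H](O[Si](C)(C)C(C)(C)C)[C@@H](C(C)=C)[C@](C)([C@@H]1CO1)[C@@H]2OC(=O)C(C)C | intermediate (not isolated)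
38 | 3-[(trimethylammonio)methyl] derivative of 35, iodide | C[N+](C)(C)CC1C(=O)O[C@@H]2[C@@H]1[C@@H](O[Si](C)(C)C(C)(C)C)[C@@H](C(C)=C)[C@](C)([C@@H]1CO1)[C@@H]2OC(=O)C(C)C.[I-] | intermediate (not isolated)
39 | (3aR,4S,5S,6R,7S,7aR)-4-[(tert-butyldimethylsilyl)oxy]-6-methyl-3-methylidene-6-[(2R)-oxiran-2-yl]-2-oxo-5-(prop-1-en-2-yl)octahydro-1-benzofuran-7-yl 2-methylpropanoate | C=C1C(=O)O[C@@H]2[C@@H]1[C@@H](O[Si](C)(C)C(C)(C)C)[C@@H](C(C)=C)[C@](C)([C@@H]1CO1)[C@@H]2OC(=O)C(C)C | intermediate
40 | (3aS,4S,5S,6R,7S,7aR)-4-hydroxy-6-methyl-3-methylidene-6-[(2R)-oxiran-2-yl]-2-oxo-5-(prop-1-en-2-yl)octahydro-1-benzofuran-7-yl 2-methylpropanoate | C=C1C(=O)O[C@@H]2[C@@H]1[C@@H](O)[C@@H](C(C)=C)[C@](C)([C@@H]1CO1)[C@@H]2OC(=O)C(C)C | intermediate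
41 | (3aS,4S,5S,6R,7S,7aR)-4-hydroxy-5-(3-hydroxyprop-1-en-2-yl)-6-methyl-3-methylidene-6-[(2R)-oxiran-2-yl]-2-oxooctahydro-1-benzofuran-7-yl 2-methylpropanoate | C=C1C(=O)O[C@@H]2[C@@H]1[C@@H](O)[C@@H](C(=C)CO)[C@](C)([C@@H]1CO1)[C@@H]2OC(=O)C(C)C | intermediate
42 | (3aS,4S,5R,6R,7S,7aR)-4-hydroxy-6-methyl-3-methylidene-6-[(2R)-oxiran-2-yl]-2-oxo-5-(3-oxoprop-1-en-2-yl)octahydro-1-benzofuran-7-yl 2-methylpropanoate (CNP0519565.1) | C=C1C(=O)O[C@@H]2[C@@H]1[C@@H](O)[C@@H](C(=C)C=O)[C@](C)([C@@H]1CO1)[C@@H]2OC(=O)C(C)C | target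

**Step count and risk**

Total step count: 26. Longest linear sequence: 22 steps (steps 1 to 7, then 12 to 26).

Steps most likely to fail:

1. Step 19. The reductive coupling may stop at simple reduction of the two aldehydes, may couple with poor facial selectivity, or C7 may epimerise before the ring closes. Fallback: the C8–C9 bond would be made by olefin metathesis and the glycol by osmylation, with the isopropenyl group still masked as its methyl ketone. It sets out from methyl ketone 25. KOH then MeI as in step 17 should give the keto diol ester F1, Dess–Martin oxidation the keto dialdehyde F2, and Ph3P=CH2 (THF, −78 °C) should methylenate the two aldehydes in preference to the hindered ketone to give the diene F3. Second-generation Grubbs catalyst should close the cyclohexene F4; OsO4 (cat.) with N-methylmorpholine N-oxide should then add to the lower face, away from the pseudo-axial C6 silyloxy and C10 methyl groups, to give the cis-diol F5, which lactonises (PPTS) to the keto lactone F6. Lombardo methylenation of the ketone comes back to the route at hydroxy lactone 31.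

2. Step 12. The neopentyl-type boron enolate may add too slowly, so that enolate decay or retro-aldol cleavage erodes conversion and selectivity. Fallback: the C5–C6 bond would be made by enolate acylation and the carbinol by chelation-controlled reduction. It sets out from acid 9 and lactone imide 18. Acid 9 would be coupled (PivCl, Et3N; LiCl) with (R)-4-benzyloxazolidin-2-one to the diastereomeric imide F7; 18 would be hydrolysed (LiOH, H2O2) to the lactone acid F8 and converted ((COCl)2, DMF cat.) into the acid chloride F9. The chelated lithium enolate of F7 (LiN(iPr)2, THF, −78 °C), attacked on the face opposite to the benzyl group, should be acylated by F9 to the β-keto imide F10, with C5 configured as in 22; Zn(BH4)2 should reduce the chelated ketone to the syn β-hydroxy imide F11, and thiolysis with LiSEt comes back to the route at thioester 23.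

3. Step 25. Over-oxidation, slow conversion, or hydrogen abstraction at the C5 methine instead of the methyl group may spoil the allylic oxidation of a densely functionalised late intermediate. Fallback: the oxygen would be brought in through an allylic chloride. It sets out from alcohol 40: ene-type chlorination of the isopropenyl group by HOCl (Ca(OCl)2, solid CO2, CH2Cl2/H2O, 0 °C) should give the allylic chloride F12, and N-methylmorpholine N-oxide (MeCN, rt) should oxidise the primary allylic chloride directly to the enal, coming back to the route at target 42.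

**Further compounds**

F1 | step 19 | methyl (3R,4R,5S,6S)-5-acetyl-4-[(tert-butyldimethylsilyl)oxy]-6-[(4R)-2,2-dimethyl-1,3-dioxolan-4-yl]-7-hydroxy-3-(hydroxymethyl)-6-methylheptanoate | OC[C@@H](CC(=O)OC)[C@@H](O[Si](C)(C)C(C)(C)C)[C@@H](C(C)=O)[C@@](C)(CO)[C@@H]1COC(C)(C)O1
F2 | step 19 | keto dialdehyde: 29 with acetyl in place of prop-1-en-2-yl | O=C[C@@H](CC(=O)OC)[C@@H](O[Si](C)(C)C(C)(C)C)[C@@H](C(C)=O)[C@](C)([C@@H]1COC(C)(C)O1)C=O
F3 | step 19 | diene: F2 with both formyl groups converted into vinyl groups | C=C[C@@H](CC(=O)OC)[C@@H](O[Si](C)(C)C(C)(C)C)[C@@H](C(C)=O)[C@](C)([C@@H]1COC(C)(C)O1)C=C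
F4 | step 19 | cyclohexene: methyl 2-[5-acetyl-6-silyloxy-4-(dioxolanyl)-4-methylcyclohex-2-en-1-yl]acetate (C8=C9) | COC(=O)C[C@H]1[C@@H](O[Si](C)(C)C(C)(C)C)[C@@H](C(C)=O)[C@](C)([C@@H]2COC(C)(C)O2)C=C1
F5 | step 19 | cis-diol: 30 with acetyl in place of prop-1-en-2-yl | COC(=O)C[C@H]1[C@@H](O[Si](C)(C)C(C)(C)C)[C@@H](C(C)=O)[C@](C)([C@@H]2COC(C)(C)O2)[C@H](O)[C@@H]1O
F6 | step 19 | keto lactone: 31 with acetyl in place of prop-1-en-2-yl | O=C1C[C@H]2[C@@H](O[Si](C)(C)C(C)(C)C)[C@@H](C(C)=O)[C@](C)([C@@H]3COC(C)(C)O3)[C@H](O)[C@@H]2O1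
F7 | step 12 | (2S)-4-[(4R)-4-benzyl-2-oxo-1,3-oxazolidin-3-yl]-2-[(4R)-2,2-dimethyl-1,3-dioxolan-4-yl]-2-methyl-4-oxobutyl benzoate | O=C(OC[C@@](CC(=O)N1[C@H](Cc2ccccc2)COC1=O)(C)[C@@H]1COC(C)(C)O1)c1ccccc1
F8 | step 12 | (3R)-5-oxooxolane-3-carboxylic acid | O=C1OC[C@@H](C1)C(=O)O
F9 | step 12 | (3R)-5-oxooxolane-3-carbonyl chloride | O=C1OC[C@@H](C1)C(=O)Cl
F10 | step 12 | β-keto imide: C6 ketone of F11 | O=C1OC[C@@H](C1)C(=O)[C@@H](C(=O)N1[C@H](Cc2ccccc2)COC1=O)[C@@](C)(COC(=O)c1ccccc1)[C@@H]1COC(C)(C)O1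
F11 | step 12 | syn β-hydroxy imide: 22 with the (4R)-4-benzyl auxiliary | O=C1OC[C@@H](C1)[C@@H](O)[C@@H](C(=O)N1[C@H](Cc2ccccc2)COC1=O)[C@@](C)(COC(=O)c1ccccc1)[C@@H]1COC(C)(C)O1
F12 | step 25 | allylic chloride: 40 with 3-chloroprop-1-en-2-yl in place of prop-1-en-2-yl | C=C1C(=O)O[C@@H]2[C@@H]1[C@@H](O)[C@@H](C(=C)CCl)[C@](C)([C@@H]1CO1)[C@@H]2OC(=O)C(C)C
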